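**Retrosynthetic overview**

1. Target 37 comes from the 3-keto-1(10)E,4Z-germacradienolide 35; the C1–C10 oxirane and the C3 carbinol are made last (dioxirane epoxidation, Luche reduction).
2. Feature used: in the ten-membered ring the arc C10–C1–C2–C3–C4–C5 (C1=C10 E, C4=C5 Z, oxygen on C3) is a ring-opened cyclohexa-1,3-diene. 35 therefore comes from silyl trienol ether 34, and 34 from the cis-fused 10-epi-eudesmanolide dienol ether 33 by cutting C5–C10, so that rings A and B merge (photochemical conrotatory 6π opening).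
3. 33 comes from enone acid 25: γ-hydroxylation at C6, hydroxyl-directed hydrogenation (5α-H, cis fusion), lactonisation, selenoxide eliminations (C1=C2, C11=C13), dienol silylation.
4. 25 comes from Robinson annulation of ethyl vinyl ketone onto ketone 13 (C10 quaternary centre), C8 inversion by oxidation/reduction, esterification with epoxy acid 5 (Sharpless epoxidation, from tiglic acid) and C12 oxidation. 13 comes from (S)-carvone by α′-oxygenation and Wharton transposition.
5. Ring order: ring B (carvone), ring A (Robinson), γ-lactone, ten-membered ring (key step), oxirane.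

Key step: step 20

Remark: eudesmane/germacrane numbering is used (C14 on C10, C15 on C4, C11–C13 on C7; α/β as in the usual drawing with the C7 side chain β). Centres that are erased later (C2 of 13, C4 and C11 of 28–31, C4 of 32, the selenium-bearing carbons of 31) are drawn as the expected epimer and their configuration does not matter.

**Route**

Step 1
Reactants: 1 tiglic acid
Product: 2 (E)-2-methylbut-2-en-1-ol
Conditions: LiAlH4, Et2O, 0 → 25 °C; aqueous work-up
Reagents that add atoms: none
Why: Hydride reduction of the carboxylic acid by LiAlH4 should give the allylic alcohol with the E double bond untouched.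

Step 2
Reactants: 2 (E)-2-methylbut-2-en-1-ol
Product: 3 [(2R,3R)-2,3-dimethyloxiran-2-yl]methanol
Conditions: Ti(OiPr)4 (10 mol%), D-(−)-diethyl tartrate (12 mol%), t-BuOOH, 4 Å MS, CH2Cl2, −20 °C
Reagents that add atoms: tert-butyl hydroperoxide, CC(C)(C)OO
Why: Sharpless asymmetric epoxidation of an E-trisubstituted allylic alcohol; the D-(−)-tartrate complex delivers oxygen to the face that gives the (2R,3R)-epoxide (the L-(+)-tartrate gives 2S,3S).

Step 3
Reactants: 3 [(2R,3R)-2,3-dimethyloxiran-2-yl]methanol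
Product: 5 (2S,3R)-2,3-dimethyloxirane-2-carboxylic acid, via epoxy aldehyde 4 (not isolated)
Conditions: RuCl3·xH2O (2 mol%), NaIO4, CCl4–MeCN–H2O, 25 °C
Reagents that add atoms: water, O
Why: RuO4 oxidation (Sharpless conditions) of a 2,3-epoxy alcohol to the glycidic acid should leave the oxirane and both stereocentres intact (the C2 descriptor changes from R to S only through the priority change).

Step 4
Reactants: 6 (S)-carvone
Product: 8 (5R,6R)-6-(tert-butyldimethylsilyloxy)-2-methyl-5-(prop-1-en-2-yl)cyclohex-2-en-1-one, via silyl dienol ether 7 (not isolated)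
Conditions: LiN(iPr)2, THF, −78 °C; TBSCl, DMPU, −78 → 0 °C; then mCPBA, hexane, −15 → 25 °C
Reagents that add atoms: tert-butyldimethylsilyl chloride, CC(C)(C)[Si](C)(C)Cl; 3-chloroperbenzoic acid, OOC(=O)c1cccc(Cl)c1
Why: Kinetic α′-deprotonation and O-silylation give the cross-conjugated dienol ether, and Rubottom oxidation puts oxygen on C6 anti to the neighbouring isopropenyl group with silyl migration to the new oxygen (5,6-trans).

Step 5
Reactants: 8 (5R,6R)-6-(tert-butyldimethylsilyloxy)-2-methyl-5-(prop-1-en-2-yl)cyclohex-2-en-1-one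
Product: 9 2,3-epoxide of 8 (oxirane trans to the isopropenyl group)
Conditions: t-BuOOH, BnMe3N+ OH− (10 mol%), THF, 0 °C
Reagents that add atoms: tert-butyl hydroperoxide, CC(C)(C)OO
Why: Weitz–Scheffer nucleophilic epoxidation of the enone; the oxirane configuration is of no consequence because only its C3–O bond survives step 6 and is oxidised in step 7.

Step 6
Reactants: 9 2,3-epoxide of 8
Product: 11 (1S,4S,5R)-4-(tert-butyldimethylsilyloxy)-2-methyl-5-(prop-1-en-2-yl)cyclohex-2-en-1-ol, via epoxy hydrazone 10 (not isolated)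
Conditions: N2H4·H2O, AcOH (cat.), MeOH, 0 → 25 °C
Reagents that add atoms: none
Why: Wharton transposition: the epoxy hydrazone loses N2 and gives the transposed allylic alcohol, so that the silyloxy carbon ends up γ to the future carbonyl.

Step 7
Reactants: 11 (1S,4S,5R)-4-(tert-butyldimethylsilyloxy)-2-methyl-5-(prop-1-en-2-yl)cyclohex-2-en-1-ol
Product: 12 (4S,5R)-4-(tert-butyldimethylsilyloxy)-2-methyl-5-(prop-1-en-2-yl)cyclohex-2-en-1-one
Conditions: Dess–Martin periodinane, pyridine, CH2Cl2, 0 → 25 °C
Reagents that add atoms: none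
Why: Dess–Martin oxidation of a secondary allylic alcohol under buffered, non-epimerising conditions.

Step 8
Reactants: 12 (4S,5R)-4-(tert-butyldimethylsilyloxy)-2-methyl-5-(prop-1-en-2-yl)cyclohex-2-en-1-one
Product: 13 (4S,5R)-4-(tert-butyldimethylsilyloxy)-2-methyl-5-(prop-1-en-2-yl)cyclohexan-1-one (C2 epimers)
Conditions: LiBH(s-Bu)3 (L-Selectride), THF, −78 °C; H2O
Reagents that add atoms: none
Why: Conjugate (1,4) hydride reduction of a β-unsubstituted cyclohexenone by L-Selectride, as for carvone itself; the isopropenyl group is not touched.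

Step 9
Reactants: 13 (4S,5R)-4-(tert-butyldimethylsilyloxy)-2-methyl-5-(prop-1-en-2-yl)cyclohexan-1-one; 14 ethyl vinyl ketone
Product: 17 8α-(tert-butyldimethylsilyloxy)-10-epi-eudesma-4,11-dien-3-one (7β-isopropenyl and 10α-methyl), via Michael adduct 15 (not isolated), via ketol 16 (not isolated)
Conditions: NaOEt (0.2 equiv), EtOH, 0 → 25 °C, then 70 °C
Reagents that add atoms: ethyl vinyl ketone (14), CCC(=O)C=C
Why: Robinson annulation: the more substituted enolate reacts through a chair with equatorial isopropenyl and silyloxy groups, the chain enters axially and cis to the isopropenyl group (C10 methyl trans to it, as in the dihydrocarvone to 10-epi-α-cyperone case), and aldol condensation closes ring A.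

Step 10
Reactants: 17 8α-(tert-butyldimethylsilyloxy)-10-epi-eudesma-4,11-dien-3-one
Product: 18 8α-hydroxy-10-epi-eudesma-4,11-dien-3-one
Conditions: HF·pyridine, THF, 0 → 25 °C
Reagents that add atoms: none
Why: Fluoride-mediated cleavage of the secondary silyl ether; enone and isopropenyl group are inert.

Step 11
Reactants: 18 8α-hydroxy-10-epi-eudesma-4,11-dien-3-one
Product: 19 10-epi-eudesma-4,11-diene-3,8-dione
Conditions: Dess–Martin periodinane, pyridine, CH2Cl2, 0 °C
Reagents that add atoms: none
Why: Dess–Martin oxidation under neutral conditions, chosen so that the β,γ-unsaturated ketone neither conjugates nor epimerises at C7.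

Step 12
Reactants: 19 10-epi-eudesma-4,11-diene-3,8-dione
Product: 20 8β-hydroxy-10-epi-eudesma-4,11-dien-3-one
Conditions: NaBH4, MeOH–CH2Cl2, −78 °C
Reagents that add atoms: none
Why: Chemoselective borohydride reduction of the saturated ketone in the presence of the tetrasubstituted enone; with the C10 methyl and the C7 isopropenyl both axial on ring B, hydride should add anti to the adjacent isopropenyl group and give the equatorial 8β-alcohol, which is also the more stable epimer (the 8α-alcohol is syn-diaxial to the C10 methyl).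

Step 13
Reactants: 20 8β-hydroxy-10-epi-eudesma-4,11-dien-3-one; 5 (2S,3R)-2,3-dimethyloxirane-2-carboxylic acid
Product: 22 8β-[(2S,3R)-2,3-dimethyloxirane-2-carbonyloxy]-10-epi-eudesma-4,11-dien-3-one, via mixed anhydride 21 (not isolated)
Conditions: 2,4,6-trichlorobenzoyl chloride, Et3N, THF, 25 °C; then 20, DMAP, toluene, 25 °C
Reagents that add atoms: (2S,3R)-2,3-dimethyloxirane-2-carboxylic acid (5), OC(=O)[C@@]1(C)O[C@@H]1C
Why: Yamaguchi esterification of the unhindered equatorial alcohol with retention at C8; the acid has no α-hydrogen and cannot epimerise.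

Step 14
Reactants: 22 8β-[(2S,3R)-2,3-dimethyloxirane-2-carbonyloxy]-10-epi-eudesma-4,11-dien-3-one
Product: 23 12-hydroxy derivative of 22 (2-substituted allylic alcohol on C7)
Conditions: SeO2 (cat.), t-BuOOH, CH2Cl2, 25 °C
Reagents that add atoms: selenium dioxide, O=[Se]=O (oxygen carrier, reoxidised by tert-butyl hydroperoxide, CC(C)(C)OO)
Why: SeO2 allylic oxidation (ene reaction, then [2,3] shift) attacks the electron-rich isopropenyl group at its methyl group and leaves the electron-poor enone alone.

Step 15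
Reactants: 23 12-hydroxy derivative of 22
Product: 25 8β-[(2S,3R)-2,3-dimethyloxirane-2-carbonyloxy]-3-oxo-10-epi-eudesma-4,11(13)-dien-12-oic acid, via enal 24 (not isolated)
Conditions: MnO2, CH2Cl2, 25 °C; filter; NaClO2, NaH2PO4, 2-methyl-2-butene, t-BuOH–H2O, 0 → 25 °C
Reagents that add atoms: sodium chlorite, [Na+].[O-]Cl=O
Why: MnO2 oxidation of the allylic alcohol followed by Pinnick oxidation of the enal gives the acrylic acid at a buffered pH that the oxirane tolerates.

Step 16
Reactants: 25 8β-acyloxy-3-oxo-10-epi-eudesma-4,11(13)-dien-12-oic acid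
Product: 27 6α-hydroxy derivative of 25, via bis-silyl derivative 26 (not isolated)
Conditions: TBSOTf, Et3N, CH2Cl2, 0 °C; then dimethyldioxirane, acetone–CH2Cl2, −78 → −40 °C; pH 7 aqueous work-up
Reagents that add atoms: dimethyldioxirane, CC1(C)OO1
Why: Soft enolisation gives the 3,5-dienol silyl ether, and vinylogous Rubottom oxidation hydroxylates C6 on the α face, syn to the axial C10 methyl as in steroidal 3,5-dienol ethers and anti to the axial C7 side chain.

Step 17
Reactants: 27 6α-hydroxy-8β-acyloxy-3-oxo-10-epi-eudesma-4,11(13)-dien-12-oic acid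
Product: 29 8β-[(2S,3R)-2,3-dimethyloxirane-2-carbonyloxy]-3-oxo-10-epi-5α-eudesman-6α,12-olide (cis-fused decalone; trans-fused lactone), via saturated hydroxy acid 28 (not isolated)
Conditions: [Ir(cod)(PCy3)(py)]PF6 (5 mol%), H2 (1 atm), CH2Cl2, 25 °C; then PPTS (cat.), 25 °C
Reagents that add atoms: none
Why: Hydroxyl-directed homogeneous hydrogenation: iridium bound to the axial 6α-hydroxyl delivers H2 to C4 and C5 from the α face (5α-H, cis to the C10 methyl, cis ring fusion), the acrylic double bond is saturated as well, and after the ring-B flip the diequatorial 6α-OH and C12 acid close to the trans-fused γ-lactone under acid catalysis.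

Step 18
Reactants: 29 8β-acyloxy-3-oxo-10-epi-5α-eudesman-6α,12-olide
Product: 32 8β-[(2S,3R)-2,3-dimethyloxirane-2-carbonyloxy]-3-oxo-10-epi-5α-eudesma-1,11(13)-dien-6α,12-olide, via bis(trimethylsilyl) derivative 30 (not isolated), via bis-selenide 31 (not isolated)
Conditions: Me3SiCl then LiN(iPr)2 (in situ quench), THF, −78 °C; PhSeCl, −78 → 0 °C; then 30% H2O2, pyridine, CH2Cl2, 0 → 25 °C
Reagents that add atoms: none
Why: α-Selenenylation and selenoxide syn elimination: in situ silylation traps the kinetic C2 enolate and the lactone enolate at once (no time for acyl transfer from the C8 ester), and oxidation should give the C1=C2 enone and the exocyclic C11=C13 methylene (the usual outcome for trans-fused lactones, although some endocyclic 7(11)-ene is possible).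

Step 19
Reactants: 32 8β-acyloxy-3-oxo-10-epi-5α-eudesma-1,11(13)-dien-6α,12-olide
Product: 33 3-(tert-butyldimethylsilyloxy)-8β-[(2S,3R)-2,3-dimethyloxirane-2-carbonyloxy]-10-epi-5α-eudesma-1,3,11(13)-trien-6α,12-olide
Conditions: TBSOTf, Et3N, CH2Cl2, 0 → 25 °C
Reagents that add atoms: tert-butyldimethylsilyl triflate, CC(C)(C)[Si](C)(C)OS(=O)(=O)C(F)(F)F
Why: Soft enolisation (silyl triflate and amine) can remove only the C4 hydrogen, since C2 is vinylic and C10 quaternary, and gives the cross-conjugated 3-silyloxy-1,3-diene; lactone and ester have no α-hydrogen.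

Step 20
Reactants: 33 3-silyloxy-10-epi-5α-eudesma-1,3,11(13)-trien-6α,12-olide 8β-ester
Product: 34 3-(tert-butyldimethylsilyloxy)-8β-[(2S,3R)-2,3-dimethyloxirane-2-carbonyloxy]germacra-1(10)E,2,4Z,11(13)-tetraen-6α,12-olide (C2=C3 with C1 and C4 cis)
Conditions: hν (300 nm, Pyrex), degassed THF, −78 °C; solution kept cold
Reagents that add atoms: none
Why: Excitation of the ring-A silyloxydiene triggers conrotatory 6π electrocyclic opening, the reaction by which fused cyclohexa-1,3-dienes (hexalins, provitamin D) give cyclodecatrienes and previtamins. No ring is closed by bond formation: the ten-membered ring arises by scission of the C5–C10 σ bond shared by rings A and B, and no stereocentre is created because C5 and C10 become trigonal. The trans-fused lactone holds ring B as a chair, so on ring A C6 is pseudoaxial and C9 pseudoequatorial (5-H and the C10 methyl lie on the face of O6), which fixes the helical twist of the diene. Conrotation that continues this twist turns C6 inward and C9 outward, giving Z C4=C5, E C1=C10 and the cis C2=C3 bond. The step needs this one conrotatory sense and must stop before the triene reacts further: the first is secured by the cis ring fusion and the locked chair, the second by irradiating near 300 nm, where the twisted triene should absorb less than the diene, at −78 °C and by taking the cold solution straight into step 21.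

Step 21
Reactants: 34 3-silyloxy-germacra-1(10)E,2,4Z,11(13)-tetraen-6α,12-olide 8β-ester
Product: 35 8β-[(2S,3R)-2,3-dimethyloxirane-2-carbonyloxy]-3-oxogermacra-1(10)E,4Z,11(13)-trien-6α,12-olide
Conditions: Bu4NF, AcOH, THF, −78 → −40 °C
Reagents that add atoms: none
Why: Fluoride cleavage of the silyl enol ether and kinetic α-protonation at C2 give the C3 ketone conjugated with C4=C5 and leave C1=C10 isolated, which removes the triene before thermal disrotatory reclosure.

Step 22
Reactants: 35 3-oxogermacra-1(10)E,4Z,11(13)-trien-6α,12-olide 8β-ester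
Product: 36 (1R,10R)-1,10-epoxy-8β-[(2S,3R)-2,3-dimethyloxirane-2-carbonyloxy]-3-oxogermacra-4Z,11(13)-dien-6α,12-olide
Conditions: dimethyldioxirane, acetone–CH2Cl2, −40 → −20 °C
Reagents that add atoms: dimethyldioxirane, CC1(C)OO1
Why: Dioxirane epoxidation under neutral conditions should take the only electron-rich alkene (C4=C5 and C11=C13 are carbonyl-conjugated) on the outer face of the E-olefin in the conformer with the C10 methyl β, as is usual for germacranolides, giving the trans 1β,10α-epoxide.

Step 23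
Reactants: 36 (1R,10R)-1,10-epoxy-3-oxogermacra-4Z,11(13)-dien-6α,12-olide 8β-ester
Product: 37 target, (1R,3S,6R,7R,8R,10R)-1,10-epoxy-3-hydroxy-8-[(2S,3R)-2,3-dimethyloxirane-2-carbonyloxy]germacra-4Z,11(13)-dien-6,12-olide
Conditions: NaBH4, CeCl3·7H2O, MeOH, −78 °C
Reagents that add atoms: none
Why: Luche reduction gives 1,2-reduction of the enone without conjugate reduction of the α-methylene lactone; hydride is expected to approach the C3 carbonyl from the outer α face of the ten-membered ring and give the 3β (3S) alcohol.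

**Compound list**

1 | tiglic acid, (E)-2-methylbut-2-enoic acid | C/C=C(\C)C(=O)O | starting material
2 | (E)-2-methylbut-2-en-1-ol | C/C=C(\C)CO | intermediate
3 | [(2R,3R)-2,3-dimethyloxiran-2-yl]methanol | OC[C@@]1(C)O[C@@H]1C | intermediate
4 | (2S,3R)-2,3-dimethyloxirane-2-carbaldehyde | O=C[C@@]1(C)O[C@@H]1C | intermediate (not isolated)
5 | (2S,3R)-2,3-dimethyloxirane-2-carboxylic acid | OC(=O)[C@@]1(C)O[C@@H]1C | intermediate
6 | (S)-carvone | CC1=CC[C@@H](CC1=O)C(C)=C | starting material
7 | cross-conjugated TBS dienol ether of 6 (C1–OSi, C1=C6, C2=C3) | CC1=CC[C@@H](C=C1O[Si](C)(C)C(C)(C)C)C(C)=C | intermediate (not isolated)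
8 | (5R,6R)-6-(tert-butyldimethylsilyloxy)-2-methyl-5-(prop-1-en-2-yl)cyclohex-2-en-1-one | CC1=CC[C@@H]([C@@H](O[Si](C)(C)C(C)(C)C)C1=O)C(C)=C | intermediate
9 | 2,3-epoxide of 8, oxirane trans to isopropenyl | C[C@]12O[C@H]1C[C@@H]([C@@H](O[Si](C)(C)C(C)(C)C)C2=O)C(C)=C | intermediate
10 | hydrazone of 9 | C[C@]12O[C@H]1C[C@@H]([C@@H](O[Si](C)(C)C(C)(C)C)C2=NN)C(C)=C | intermediate (not isolated)
11 | (1S,4S,5R)-4-(tert-butyldimethylsilyloxy)-2-methyl-5-(prop-1-en-2-yl)cyclohex-2-en-1-ol | CC1=C[C@H](O[Si](C)(C)C(C)(C)C)[C@@H](C(C)=C)C[C@@H]1O | intermediate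
12 | (4S,5R)-4-(tert-butyldimethylsilyloxy)-2-methyl-5-(prop-1-en-2-yl)cyclohex-2-en-1-one | CC1=C[C@H](O[Si](C)(C)C(C)(C)C)[C@@H](C(C)=C)CC1=O | intermediate
13 | (4S,5R)-4-(tert-butyldimethylsilyloxy)-2-methyl-5-(prop-1-en-2-yl)cyclohexan-1-one, C2 epimers | CC1C[C@H](O[Si](C)(C)C(C)(C)C)[C@@H](C(C)=C)CC1=O | intermediate
14 | ethyl vinyl ketone (pent-1-en-3-one) | CCC(=O)C=C | starting material
15 | Michael adduct, 2-methyl-2-(3-oxopentyl) ketone with the new chain cis to isopropenyl | CCC(=O)CC[C@@]1(C)C[C@H](O[Si](C)(C)C(C)(C)C)[C@@H](C(C)=C)CC1=O | intermediate (not isolated)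
16 | aldol ketol, 5-hydroxy-8α-silyloxy-10-epi-eudesm-11-en-3-one | CC1C(=O)CC[C@@]2(C)C[C@H](O[Si](C)(C)C(C)(C)C)[C@@H](C(C)=C)CC12O | intermediate (not isolated)
17 | 8α-(tert-butyldimethylsilyloxy)-10-epi-eudesma-4,11-dien-3-one | CC1=C2C[C@H](C(C)=C)[C@@H](O[Si](C)(C)C(C)(C)C)C[C@]2(C)CCC1=O | intermediate
18 | 8α-hydroxy-10-epi-eudesma-4,11-dien-3-one | CC1=C2C[C@H](C(C)=C)[C@@H](O)C[C@]2(C)CCC1=O | intermediate
19 | 10-epi-eudesma-4,11-diene-3,8-dione | CC1=C2C[C@H](C(C)=C)C(=O)C[C@]2(C)CCC1=O | intermediate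
20 | 8β-hydroxy-10-epi-eudesma-4,11-dien-3-one | CC1=C2C[C@H](C(C)=C)[C@H](O)C[C@]2(C)CCC1=O | intermediate
21 | mixed anhydride of 5 with 2,4,6-trichlorobenzoic acid | O=C(OC(=O)c1c(Cl)cc(Cl)cc1Cl)[C@@]2(C)O[C@@H]2C | intermediate (not isolated)
22 | 8β-[(2S,3R)-2,3-dimethyloxirane-2-carbonyloxy]-10-epi-eudesma-4,11-dien-3-one | CC1=C2C[C@H](C(C)=C)[C@H](OC(=O)[C@@]3(C)O[C@@H]3C)C[C@]2(C)CCC1=O | intermediate
23 | 12-hydroxy derivative of 22 | CC1=C2C[C@H](C(CO)=C)[C@H](OC(=O)[C@@]3(C)O[C@@H]3C)C[C@]2(C)CCC1=O | intermediate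
24 | 12-al (enal) derived from 23 | CC1=C2C[C@H](C(C=O)=C)[C@H](OC(=O)[C@@]3(C)O[C@@H]3C)C[C@]2(C)CCC1=O | intermediate (not isolated)
25 | 8β-acyloxy-3-oxo-10-epi-eudesma-4,11(13)-dien-12-oic acid | CC1=C2C[C@H](C(C(=O)O)=C)[C@H](OC(=O)[C@@]3(C)O[C@@H]3C)C[C@]2(C)CCC1=O | intermediate
26 | 3,5-dienol TBS ether and TBS ester of 25 | CC1=C(O[Si](C)(C)C(C)(C)C)CC[C@@]2(C)C[C@@H](OC(=O)[C@@]3(C)O[C@@H]3C)[C@@H](C(=C)C(=O)O[Si](C)(C)C(C)(C)C)C=C12 | intermediate (not isolated)
27 | 6α-hydroxy-8β-acyloxy-3-oxo-10-epi-eudesma-4,11(13)-dien-12-oic acid | CC1=C2[C@@H](O)[C@H](C(=C)C(=O)O)[C@H](OC(=O)[C@@]3(C)O[C@@H]3C)C[C@]2(C)CCC1=O | intermediate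
28 | 6α-hydroxy-8β-acyloxy-3-oxo-10-epi-5α-eudesman-12-oic acid (4β-methyl) | OC(=O)C(C)[C@@H]1[C@H](OC(=O)[C@@]2(C)O[C@@H]2C)C[C@]3(C)CCC(=O)[C@H](C)[C@@H]3[C@H]1O | intermediate (not isolated)
29 | 8β-acyloxy-3-oxo-10-epi-5α-eudesman-6α,12-olide | C[C@H]1C(=O)O[C@H]2[C@H]1[C@H](OC(=O)[C@@]3(C)O[C@@H]3C)C[C@]3(C)CCC(=O)[C@H](C)[C@H]23 | intermediate
30 | C2=C3 trimethylsilyl enol ether and lactone silyl ketene acetal of 29 | CC1=C(O[Si](C)(C)C)O[C@H]2[C@H]1[C@H](OC(=O)[C@@]3(C)O[C@@H]3C)C[C@]3(C)CC=C(O[Si](C)(C)C)[C@H](C)[C@H]23 | intermediate (not isolated)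
31 | 2,11-bis(phenylseleno) derivative of 29 | CC1([Se]c4ccccc4)C(=O)O[C@H]2[C@H]1[C@H](OC(=O)[C@@]3(C)O[C@@H]3C)C[C@]3(C)CC([Se]c5ccccc5)C(=O)[C@H](C)[C@H]23 | intermediate (not isolated)
32 | 8β-acyloxy-3-oxo-10-epi-5α-eudesma-1,11(13)-dien-6α,12-olide | C=C1C(=O)O[C@H]2[C@H]1[C@H](OC(=O)[C@@]3(C)O[C@@H]3C)C[C@]3(C)C=CC(=O)[C@H](C)[C@H]23 | intermediate
33 | 3-(tert-butyldimethylsilyloxy)-8β-acyloxy-10-epi-5α-eudesma-1,3,11(13)-trien-6α,12-olide | C=C1C(=O)O[C@H]2[C@H]1[C@H](OC(=O)[C@@]3(C)O[C@@H]3C)C[C@]3(C)C=CC(O[Si](C)(C)C(C)(C)C)=C(C)[C@H]23 | intermediate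
34 | 3-(tert-butyldimethylsilyloxy)-8β-acyloxygermacra-1(10)E,2,4Z,11(13)-tetraen-6α,12-olide | C=C1C(=O)O[C@@H]2/C=C(/C)\C(O[Si](C)(C)C(C)(C)C)=C/C=C(\C)C[C@@H](OC(=O)[C@@]3(C)O[C@@H]3C)[C@@H]12 | intermediate
35 | 8β-acyloxy-3-oxogermacra-1(10)E,4Z,11(13)-trien-6α,12-olide | C=C1C(=O)O[C@@H]2/C=C(/C)C(=O)C/C=C(\C)C[C@@H](OC(=O)[C@@]3(C)O[C@@H]3C)[C@@H]12 | intermediate
36 | (1R,10R)-1,10-epoxy-8β-acyloxy-3-oxogermacra-4Z,11(13)-dien-6α,12-olide | C=C1C(=O)O[C@@H]2/C=C(/C)C(=O)C[C@H]3O[C@]3(C)C[C@@H](OC(=O)[C@@]3(C)O[C@@H]3C)[C@@H]12 | intermediate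
37 | CNP0268255.5, 1β,10α-epoxy-3β-hydroxy-8β-[(2S,3R)-2,3-dimethyloxirane-2-carbonyloxy]germacra-4Z,11(13)-dien-6α,12-olide | C=C1C(=O)O[C@@H]2/C=C(/C)[C@@H](O)C[C@H]3O[C@]3(C)C[C@@H](OC(=O)[C@@]3(C)O[C@@H]3C)[C@@H]12 | target

(In 25–36, "acyloxy" is the (2S,3R)-2,3-dimethyloxirane-2-carbonyloxy group.)

**Step count**

Total: 23 steps. Longest linear sequence: 20 steps (steps 4–23, from (S)-carvone 6 to 37); the epoxy acid 5 is made in 3 steps and joined in step 13.

**Steps most likely to fail**

Step 20 (key step). The irradiation may stall at a photostationary mixture poor in triene. The triene may also react further on over-irradiation, or reclose thermally (disrotatory, to a trans-fused diene) while the labile silyl trienol ether is handled. The fallback sets out from 32 and changes the substrate to one whose triene can be separated and the diene recycled. 32 is O-acetylated (KN(SiMe3)2, THF, −78 °C; Ac2O) to the cross-conjugated dienol acetate F1. Irradiation at 300 nm and −40 °C gives the trienyl acetate F2, which should tolerate chromatography at low temperature, so that recovered F1 can be irradiated again. The enol acetate is then cleaved under neutral conditions with Bu3SnOMe (THF, 0 °C; pH 7 buffer), with protonation at C2, and the route is rejoined at 35.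

Step 12. Hydride delivery to the C8 carbonyl may show poor facial selectivity, because the axial C10 methyl shields the face opposite to the isopropenyl group, and 19 may epimerise at C7 or conjugate before it is reduced. The fallback sets out from 18 and avoids the ketone altogether. The axial 8α-alcohol of 18 is esterified directly with acid 5 under Mitsunobu conditions (PPh3, diisopropyl azodicarboxylate, toluene, 0 → 25 °C). SN2 displacement with inversion gives the equatorial 8β-ester, and the route is rejoined at 22; no new compound is made.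

Step 22. The oxidant may attack the other face of C1=C10 (reaction through the conformer with the C10 methyl α), so that the epoxide diastereomer ratio is set by the conformer population and not by the reagent. The fallback sets out from 35 and replaces substrate control by reagent control. Shi epoxidation with the D-fructose-derived ketone (which gives R,R-epoxides from E-olefins), KHSO5, MeCN–dimethoxymethane–aqueous buffer at pH 8, −10 °C, should give 36 directly; no new compound is made.

**Further compounds**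

F1 | step 20 | 3-acetoxy-8β-acyloxy-10-epi-5α-eudesma-1,3,11(13)-trien-6α,12-olide (dienol acetate of 32) | C=C1C(=O)O[C@H]2[C@H]1[C@H](OC(=O)[C@@]3(C)O[C@@H]3C)C[C@]3(C)C=CC(OC(C)=O)=C(C)[C@H]23
F2 | step 20 | 3-acetoxy-8β-acyloxygermacra-1(10)E,2,4Z,11(13)-tetraen-6α,12-olide | C=C1C(=O)O[C@@H]2/C=C(/C)\C(OC(C)=O)=C/C=C(\C)C[C@@H](OC(=O)[C@@]3(C)O[C@@H]3C)[C@@H]12
F0 | step 12 | none | none
F0 | step 22 | none | none
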